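## Retrosynthetic overview

1. Feature: ring B (central ring) is a phloroglucinol whose three C–O carbons alternate with three different carbons, one bearing the CH2 arm to ring A (OMe para to butanoyl), one the CH2 arm to ring C (OMe ortho to butanoyl), one the acetyl. Without the acetyl, this C6O3 pattern is that of 4-hydroxy-6-methyl-2-pyranone, whose C3 (enol carbon) and 6-CH3 (vinylogous methyl ketone) are chemically distinct.
2. Last disconnections: the five O-benzyl groups (hydrogenolysis) and the ring B acetyl (Friedel–Crafts at the only free carbon of the three phloroglucinol rings).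
3. Key disconnection: the ring B bond between the carbon bearing the ring A arm and the C–OH carbon lying between the two arms. This leads back to a 4-benzyloxy-2-pyranone with the ring C benzyl group on C3 and a 2-(ring A aryl)ethyl chain on C6; alkoxide opening and Claisen reclosure turn that ring into ring B.
4. The C6 chain comes from aldol condensation of the 6-methyl group with a ring A benzaldehyde, then hydrogenation. The C3 benzyl group comes from reductive Knoevenagel alkylation of the lactone with a ring C benzaldehyde.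
5. Ring order: rings A and C are both bought as 2-methylphloroglucinol and dressed; putting butanoyl on before formyl gives ring A, formyl before butanoyl gives ring C. The pyranone ring is bought, and ring B is the only ring formed, last, from the pyranone.

Key step: step 13

Remark: the target has no stereocentre, so only alkene geometries in intermediates need comment; they are given where they arise.

## Route

Step 1
Reactants: 1 2-methylbenzene-1,3,5-triol
Product: 3 2,4,6-trihydroxy-3-methylbenzaldehyde, via aryl iminium chloride 2 (not isolated)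
Conditions: POCl3 (1.1 equiv), DMF, EtOAc, 0 °C to rt; then H2O, 50 °C
Reagents that add atoms: N,N-dimethylformamide CN(C)C=O (formyl carbon); water O (carbonyl oxygen)
Why: Vilsmeier–Haack formylation of a phloroglucinol; the two unsubstituted ring carbons of 1 are equivalent, so a single aldehyde should form, and the iminium group of 2 deactivates the ring toward a second formylation.

Step 2
Reactants: 3 2,4,6-trihydroxy-3-methylbenzaldehyde
Product: 4 2,6-dihydroxy-4-methoxy-3-methylbenzaldehyde
Conditions: Me2SO4 (1.0 equiv), K2CO3 (1.0 equiv), MeCN, 0 °C to rt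
Reagents that add atoms: dimethyl sulfate COS(=O)(=O)OC
Why: Williamson O-methylation; the hydroxyl para to the formyl group is the most acidic and the only one not held in a hydrogen bond to the carbonyl, so one equivalent of reagent should methylate it selectively.

Step 3
Reactants: 4 2,6-dihydroxy-4-methoxy-3-methylbenzaldehyde; 5 butanoyl chloride
Product: 6 3-butanoyl-2,6-dihydroxy-4-methoxy-5-methylbenzaldehyde
Conditions: AlCl3 (3.5 equiv), PhNO2, 0 °C to rt; then ice, aq HCl
Reagents that add atoms: none
Why: Friedel–Crafts acylation at the only unsubstituted ring carbon, which is ortho or para to all three oxygens and only meta to the formyl group, so it should behave like the second acylation of a monoacylphloroglucinol; the mixture is kept at or below rt so that AlCl3 does not cleave the methyl ether beside the new ketone.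

Step 4
Reactants: 6 3-butanoyl-2,6-dihydroxy-4-methoxy-5-methylbenzaldehyde
Product: 7 2,6-bis(benzyloxy)-3-butanoyl-4-methoxy-5-methylbenzaldehyde (ring C aldehyde)
Conditions: BnBr (2.5 equiv), K2CO3 (3 equiv), Bu4NI (cat.), DMF, 60 °C
Reagents that add atoms: benzyl bromide BrCc1ccccc1
Why: Williamson etherification; in DMF the carbonate breaks the hydrogen bonds of both ortho-hydroxyls to the carbonyl groups and the phenoxides are benzylated, which removes the acidic protons that would otherwise divert the later condensations.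

Step 5
Reactants: 1 2-methylbenzene-1,3,5-triol; 5 butanoyl chloride
Product: 8 1-(2,4,6-trihydroxy-3-methylphenyl)butan-1-one
Conditions: AlCl3 (3 equiv), PhNO2, rt to 50 °C; then ice, aq HCl
Reagents that add atoms: none
Why: Friedel–Crafts C-acylation of a phloroglucinol (any aryl ester formed first undergoes Fries shift under the same conditions); the two free ring carbons are equivalent and the monoketone is less reactive than 1, so a single ketone should result.

Step 6
Reactants: 8 1-(2,4,6-trihydroxy-3-methylphenyl)butan-1-one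
Product: 9 1-(2,6-dihydroxy-4-methoxy-3-methylphenyl)butan-1-one
Conditions: Me2SO4 (1.0 equiv), K2CO3 (1.0 equiv), acetone, rt
Reagents that add atoms: dimethyl sulfate COS(=O)(=O)OC
Why: Williamson O-methylation; the hydroxyl para to the ketone is the most acidic and is free of the hydrogen bonding that holds back the two ortho-hydroxyls, so it should be methylated selectively.

Step 7
Reactants: 9 1-(2,6-dihydroxy-4-methoxy-3-methylphenyl)butan-1-one
Product: 11 3-butanoyl-2,4-dihydroxy-6-methoxy-5-methylbenzaldehyde, via aryl iminium chloride 10 (not isolated)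
Conditions: POCl3 (1.1 equiv), DMF, EtOAc, 0 °C to rt; then H2O, 50 °C
Reagents that add atoms: N,N-dimethylformamide CN(C)C=O (formyl carbon); water O (carbonyl oxygen)
Why: Vilsmeier–Haack formylation at the only free ring carbon (ortho to OH and OMe, para to OH); with about one equivalent of reagent at 0 °C to rt the ring should react well before the hydrogen-bonded, hindered ketone.

Step 8
Reactants: 11 3-butanoyl-2,4-dihydroxy-6-methoxy-5-methylbenzaldehyde
Product: 12 2,4-bis(benzyloxy)-3-butanoyl-6-methoxy-5-methylbenzaldehyde (ring A aldehyde)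
Conditions: BnBr (2.5 equiv), K2CO3 (3 equiv), Bu4NI (cat.), DMF, 60 °C
Reagents that add atoms: benzyl bromide BrCc1ccccc1
Why: Williamson etherification of both hydrogen-bonded phenols in a dipolar aprotic solvent, as in step 4, to give an aldehyde with no acidic OH.

Step 9
Reactants: 13 4-hydroxy-6-methyl-2H-pyran-2-one; 7 2,6-bis(benzyloxy)-3-butanoyl-4-methoxy-5-methylbenzaldehyde
Product: 15 3-{[2,6-bis(benzyloxy)-3-butanoyl-4-methoxy-5-methylphenyl]methyl}-4-hydroxy-6-methyl-2H-pyran-2-one, via Knoevenagel alkylidene dione 14 (not isolated)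
Conditions: Hantzsch ester (diethyl 2,6-dimethyl-1,4-dihydropyridine-3,5-dicarboxylate, 1.2 equiv), L-proline (20 mol %), CH2Cl2, rt to 40 °C
Reagents that add atoms: none
Why: three-component reductive alkylation; proline-mediated Knoevenagel condensation at the enolic C3 of 13 gives alkylidene dione 14, which should take a hydride from the Hantzsch ester at its benzylidene carbon faster than it adds a second molecule of 13, so the mono-benzyl lactone results.

Step 10
Reactants: 15 3-{[2,6-bis(benzyloxy)-3-butanoyl-4-methoxy-5-methylphenyl]methyl}-4-hydroxy-6-methyl-2H-pyran-2-one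
Product: 16 4-(benzyloxy)-3-{[2,6-bis(benzyloxy)-3-butanoyl-4-methoxy-5-methylphenyl]methyl}-6-methyl-2H-pyran-2-one
Conditions: BnBr (1.2 equiv), K2CO3 (1.5 equiv), DMF, rt to 50 °C
Reagents that add atoms: benzyl bromide BrCc1ccccc1
Why: Williamson O-alkylation of the vinylogous carboxylic acid; with C3 blocked the 4-oxygen is the main site of benzylation and gives the 4-benzyloxy-2-pyranone needed for the later ring opening (a 2-benzyloxy-4-pyranone isomer, if formed, would be removed by chromatography).

Step 11
Reactants: 16 4-(benzyloxy)-3-{[2,6-bis(benzyloxy)-3-butanoyl-4-methoxy-5-methylphenyl]methyl}-6-methyl-2H-pyran-2-one; 12 2,4-bis(benzyloxy)-3-butanoyl-6-methoxy-5-methylbenzaldehyde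
Product: 17 6-{(E)-2-[2,4-bis(benzyloxy)-3-butanoyl-6-methoxy-5-methylphenyl]ethenyl}-4-(benzyloxy)-3-{[2,6-bis(benzyloxy)-3-butanoyl-4-methoxy-5-methylphenyl]methyl}-2H-pyran-2-one
Conditions: Mg(OMe)2 (3 equiv), MeOH–THF, reflux; then aq HCl
Reagents that add atoms: none
Why: vinylogous aldol condensation, known for 4-alkoxy-6-methyl-2-pyranones with Mg(OMe)2; the 6-methyl group is the only position of the lactone core that can form the extended enolate now that C3 is substituted, aldehyde 12 cannot enolise at the formyl carbon, and E1cB loss of water should give the conjugated (E)-alkene.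

Step 12
Reactants: 17 the (E)-styrylpyranone of step 11
Product: 18 6-{2-[2,4-bis(benzyloxy)-3-butanoyl-6-methoxy-5-methylphenyl]ethyl}-4-(benzyloxy)-3-{[2,6-bis(benzyloxy)-3-butanoyl-4-methoxy-5-methylphenyl]methyl}-2H-pyran-2-one
Conditions: H2 (3 atm), RhCl(PPh3)3 (10 mol %), THF–EtOH, 40 °C
Reagents that add atoms: none
Why: homogeneous catalytic hydrogenation with RhCl(PPh3)3 should saturate the disubstituted styryl double bond and leave the five benzyl ethers, the two aryl ketones and the more substituted, ester-conjugated double bonds of the pyranone untouched.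

Step 13
Reactants: 18 the 3-benzyl-6-(2-arylethyl)-4-benzyloxy-2-pyranone of step 12
Product: 20 5-(benzyloxy)-2-{[2,4-bis(benzyloxy)-3-butanoyl-6-methoxy-5-methylphenyl]methyl}-4-{[2,6-bis(benzyloxy)-3-butanoyl-4-methoxy-5-methylphenyl]methyl}benzene-1,3-diol, via ring-opened methyl ester 19 (not isolated)
Conditions: NaOMe (5 equiv), MeOH–THF, 65 °C; then aq HCl
Reagents that add atoms: none
Why: Methoxide adds to the lactone carbonyl of 18 and the ring opens to the enolate of keto ester 19, in which the ester and the CH2C(=O) arm stay cis on the tetrasubstituted enol ether double bond because they were ring neighbours. Proton transfer gives the carbanion on the CH2 between the ketone and the ring A benzyl carbon; it attacks the ester carbonyl (intramolecular Claisen condensation, 6-exo-trig with the enolate double bond inside the forming ring), methoxide leaves and the cyclohexenedione enolises to aromatic ring B, so that the lactone carbonyl oxygen, the former ring oxygen (by then the ketone oxygen) and the 4-benzyloxy group end as the three ring B oxygens. The closest known reaction is the alkoxide-induced isomerisation of 4-alkoxy-6-alkyl-2-pyranones to phloroglucinol monoethers. No stereocentre is formed. The step needs closure through this less acidic alpha-prime carbanion and not through the more acidic CH2 between enol ether and ketone; ring size secures it, since the latter carbon could reach the ester only in a four-membered ring, and aromatisation to a phenoxide drains the equilibrium. The butanoyl groups of rings A and C sit meta to the bridging carbons, so their enolates cannot reach the ester in a normal ring and should stay spectators.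

Step 14
Reactants: 20 the ring B resorcinol of step 13
Product: 21 1-(6-(benzyloxy)-3-{[2,4-bis(benzyloxy)-3-butanoyl-6-methoxy-5-methylphenyl]methyl}-5-{[2,6-bis(benzyloxy)-3-butanoyl-4-methoxy-5-methylphenyl]methyl}-2,4-dihydroxyphenyl)ethan-1-one
Conditions: Ac2O (1.5 equiv), BF3·OEt2 (2 equiv), CH2Cl2, 0 °C to rt; then aq NaHCO3, MeOH
Reagents that add atoms: acetic anhydride CC(=O)OC(C)=O
Why: Friedel–Crafts C-acetylation at the only unsubstituted carbon of the three phloroglucinol rings, which is ortho to one free hydroxyl and para to the other on the most electron-rich ring; a short reaction at 0 °C to rt should spare the benzyl ethers, and the methanolic NaHCO3 quench breaks the difluoroboron chelate of the product.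

Step 15
Reactants: 21 the acetylated pentabenzyl ether of step 14
Product: 22 1-[3-({3-acetyl-5-[(3-butanoyl-2,6-dihydroxy-4-methoxy-5-methylphenyl)methyl]-2,4,6-trihydroxyphenyl}methyl)-2,6-dihydroxy-4-methoxy-5-methylphenyl]butan-1-one (target)
Conditions: H2 (1 atm), 10% Pd/C, EtOAc–MeOH, rt
Reagents that add atoms: none
Why: catalytic hydrogenolysis of all five aryl benzyl ethers; the hydrogen-bonded acylphloroglucinol ketones and the diarylmethane bridges should not be reduced under these mild conditions, and the neutral medium avoids scrambling of the methylene bridges.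

## Compound list

1 | 2-methylbenzene-1,3,5-triol | Cc1c(O)cc(O)cc1O | starting material
2 | aryl iminium chloride: N-methyl-N-[(2,4,6-trihydroxy-3-methylphenyl)methylidene]methanaminium chloride | C[N+](C)=Cc1c(O)cc(O)c(C)c1O.[Cl-] | intermediate
3 | 2,4,6-trihydroxy-3-methylbenzaldehyde | O=Cc1c(O)cc(O)c(C)c1O | intermediate
4 | 2,6-dihydroxy-4-methoxy-3-methylbenzaldehyde | O=Cc1c(O)cc(OC)c(C)c1O | intermediate
5 | butanoyl chloride | CCCC(Cl)=O | starting material
6 | 3-butanoyl-2,6-dihydroxy-4-methoxy-5-methylbenzaldehyde | O=Cc1c(O)c(C(=O)CCC)c(OC)c(C)c1O | intermediate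
7 | 2,6-bis(benzyloxy)-3-butanoyl-4-methoxy-5-methylbenzaldehyde (ring C aldehyde) | O=Cc1c(OCc2ccccc2)c(C(=O)CCC)c(OC)c(C)c1OCc1ccccc1 | intermediate
8 | 1-(2,4,6-trihydroxy-3-methylphenyl)butan-1-one | CCCC(=O)c1c(O)cc(O)c(C)c1O | intermediate
9 | 1-(2,6-dihydroxy-4-methoxy-3-methylphenyl)butan-1-one | CCCC(=O)c1c(O)cc(OC)c(C)c1O | intermediate
10 | aryl iminium chloride: N-[(3-butanoyl-2,4-dihydroxy-6-methoxy-5-methylphenyl)methylidene]-N-methylmethanaminium chloride | C[N+](C)=Cc1c(O)c(C(=O)CCC)c(O)c(C)c1OC.[Cl-] | intermediate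
11 | 3-butanoyl-2,4-dihydroxy-6-methoxy-5-methylbenzaldehyde | O=Cc1c(O)c(C(=O)CCC)c(O)c(C)c1OC | intermediate
12 | 2,4-bis(benzyloxy)-3-butanoyl-6-methoxy-5-methylbenzaldehyde (ring A aldehyde) | O=Cc1c(OCc2ccccc2)c(C(=O)CCC)c(OCc2ccccc2)c(C)c1OC | intermediate
13 | 4-hydroxy-6-methyl-2H-pyran-2-one | CC1=CC(O)=CC(=O)O1 | starting material
14 | Knoevenagel alkylidene dione: (3E)-3-{[2,6-bis(benzyloxy)-3-butanoyl-4-methoxy-5-methylphenyl]methylidene}-6-methyl-2H-pyran-2,4(3H)-dione (drawn E; either geometry reduces to 15) | CC1=CC(=O)/C(=C\c2c(OCc3ccccc3)c(C(=O)CCC)c(OC)c(C)c2OCc2ccccc2)C(=O)O1 | intermediate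
15 | 3-{[2,6-bis(benzyloxy)-3-butanoyl-4-methoxy-5-methylphenyl]methyl}-4-hydroxy-6-methyl-2H-pyran-2-one | CC1=CC(O)=C(Cc2c(OCc3ccccc3)c(C(=O)CCC)c(OC)c(C)c2OCc2ccccc2)C(=O)O1 | intermediate
16 | 4-(benzyloxy)-3-{[2,6-bis(benzyloxy)-3-butanoyl-4-methoxy-5-methylphenyl]methyl}-6-methyl-2H-pyran-2-one | CC1=CC(OCc2ccccc2)=C(Cc2c(OCc3ccccc3)c(C(=O)CCC)c(OC)c(C)c2OCc2ccccc2)C(=O)O1 | intermediate
17 | 6-{(E)-2-[2,4-bis(benzyloxy)-3-butanoyl-6-methoxy-5-methylphenyl]ethenyl}-4-(benzyloxy)-3-{[2,6-bis(benzyloxy)-3-butanoyl-4-methoxy-5-methylphenyl]methyl}-2H-pyran-2-one | O=C1OC(/C=C/c2c(OC)c(C)c(OCc3ccccc3)c(C(=O)CCC)c2OCc2ccccc2)=CC(OCc2ccccc2)=C1Cc1c(OCc2ccccc2)c(C)c(OC)c(C(=O)CCC)c1OCc1ccccc1 | intermediate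
18 | 6-{2-[2,4-bis(benzyloxy)-3-butanoyl-6-methoxy-5-methylphenyl]ethyl}-4-(benzyloxy)-3-{[2,6-bis(benzyloxy)-3-butanoyl-4-methoxy-5-methylphenyl]methyl}-2H-pyran-2-one (key-step precursor) | O=C1OC(CCc2c(OC)c(C)c(OCc3ccccc3)c(C(=O)CCC)c2OCc2ccccc2)=CC(OCc2ccccc2)=C1Cc1c(OCc2ccccc2)c(C)c(OC)c(C(=O)CCC)c1OCc1ccccc1 | intermediate
19 | ring-opened methyl ester: methyl (2E)-3-(benzyloxy)-7-[2,4-bis(benzyloxy)-3-butanoyl-6-methoxy-5-methylphenyl]-2-{[2,6-bis(benzyloxy)-3-butanoyl-4-methoxy-5-methylphenyl]methyl}-5-oxohept-2-enoate (ester and CH2C(=O) arm cis) | COC(=O)/C(Cc1c(OCc2ccccc2)c(C)c(OC)c(C(=O)CCC)c1OCc1ccccc1)=C(\CC(=O)CCc1c(OC)c(C)c(OCc2ccccc2)c(C(=O)CCC)c1OCc1ccccc1)OCc1ccccc1 | intermediate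
20 | 5-(benzyloxy)-2-{[2,4-bis(benzyloxy)-3-butanoyl-6-methoxy-5-methylphenyl]methyl}-4-{[2,6-bis(benzyloxy)-3-butanoyl-4-methoxy-5-methylphenyl]methyl}benzene-1,3-diol (key-step product) | Oc1cc(OCc2ccccc2)c(Cc2c(OCc3ccccc3)c(C)c(OC)c(C(=O)CCC)c2OCc2ccccc2)c(O)c1Cc1c(OC)c(C)c(OCc2ccccc2)c(C(=O)CCC)c1OCc1ccccc1 | intermediate
21 | 1-(6-(benzyloxy)-3-{[2,4-bis(benzyloxy)-3-butanoyl-6-methoxy-5-methylphenyl]methyl}-5-{[2,6-bis(benzyloxy)-3-butanoyl-4-methoxy-5-methylphenyl]methyl}-2,4-dihydroxyphenyl)ethan-1-one | CC(=O)c1c(O)c(Cc2c(OC)c(C)c(OCc3ccccc3)c(C(=O)CCC)c2OCc2ccccc2)c(O)c(Cc2c(OCc3ccccc3)c(C)c(OC)c(C(=O)CCC)c2OCc2ccccc2)c1OCc1ccccc1 | intermediate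
22 | 1-[3-({3-acetyl-5-[(3-butanoyl-2,6-dihydroxy-4-methoxy-5-methylphenyl)methyl]-2,4,6-trihydroxyphenyl}methyl)-2,6-dihydroxy-4-methoxy-5-methylphenyl]butan-1-one | CCCC(=O)c1c(O)c(C)c(OC)c(Cc2c(O)c(Cc3c(O)c(C)c(OC)c(C(=O)CCC)c3O)c(O)c(C(C)=O)c2O)c1O | target

## Step count and risks

Total step count: 15.
Longest linear sequence: 11 steps (steps 1, 2, 3, 4, 9, 10, 11, 12, 13, 14, 15). The ring A branch (steps 5 to 8) joins at step 11.

Steps most likely to fail:

Step 13. The Claisen closure must attack an ester on a fully substituted enoate carbon that also carries the bulky ring C benzyl group. It may be slower than relactonisation, so that 18 is simply returned, or slower than addition–elimination of methoxide at C4, which would exchange the benzyloxy group. The fallback closes ring B before the ring C arm is attached, on the unhindered substrate class for which the isomerisation is established, and then uses the symmetry of the product to place the second arm. It sets out from 13: benzylation (BnBr, K2CO3, DMF) would give 4-(benzyloxy)-6-methyl-2H-pyran-2-one F1. Condensation with 12 (Mg(OMe)2, MeOH, reflux) would give the mono-arm styrylpyranone F2, and hydrogenation (H2, RhCl(PPh3)3) the dihydro compound F3. NaOMe in MeOH should then isomerise F3 to the 2-benzyl-5-(benzyloxy)resorcinol F4, whose two free ring carbons are equivalent. Reductive Friedel–Crafts benzylation of F4 with one equivalent of aldehyde 7 (Et3SiH, CF3CO2H, CH2Cl2, 0 °C) would then place the ring C arm between OH and OBn and come back to the route at 20.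

Step 11. Addition of the magnesium dienolate to the doubly ortho-substituted, electron-rich aldehyde may be slow and reversible, so that retro-aldol, methoxide attack on the lactone or enolisation of the butanoyl groups take over during the long reflux. The fallback replaces the condensation by a C-alkylation and so also removes the hydrogenation. Aldehyde 12 would be reduced at the formyl group only (NaBH4, MeOH–THF, −20 °C; the ketone is shielded by two ortho-benzyloxy groups) to the benzylic alcohol F5 and converted with PBr3 (CH2Cl2, 0 °C) into the benzylic bromide F6. Lactone 15 would be turned into its polyanion with LiN(iPr)2 (3.2 equiv, THF, −78 °C: 4-oxide, ketone enolate and 6-CH2 carbanion) and alkylated with F6 at the last-formed, most basic carbanion, the 6-CH2, as is known for the dianion of 13 with benzyl halides. This would give the 4-hydroxy-6-(2-arylethyl)pyranone F7. O-benzylation (BnBr, K2CO3, DMF) comes back to the route at 18.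

Step 3. Complexation of the formyl group by AlCl3 may slow the acylation so much that heating is needed, and under forcing conditions AlCl3 cleaves the methyl ether ortho to the new ketone, which would erase the OMe/OH distinction of ring C. The fallback puts the ketone on first and the aldehyde on last, with no free phenol and no strong Lewis acid near the methyl ether. It sets out from 8: benzylation with 2.1 equiv BnBr (K2CO3, acetone, reflux) should take the para hydroxyl and the less hindered of the two hydrogen-bonded hydroxyls, leaving the one wedged between methyl and ketone, to give the dibenzyl ether F8. Methylation of that last hydroxyl (MeI, K2CO3, DMF, 50 °C) would give the methyl ether F9. Rieche formylation at the only free ring carbon (Cl2CHOMe, SnCl4, CH2Cl2, −20 °C) comes back to the route at 7.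

## Further compounds

F1 | step 13 | 4-(benzyloxy)-6-methyl-2H-pyran-2-one | CC1=CC(OCc2ccccc2)=CC(=O)O1
F2 | step 13 | 6-{(E)-2-[2,4-bis(benzyloxy)-3-butanoyl-6-methoxy-5-methylphenyl]ethenyl}-4-(benzyloxy)-2H-pyran-2-one | O=C1C=C(OCc2ccccc2)C=C(/C=C/c2c(OC)c(C)c(OCc3ccccc3)c(C(=O)CCC)c2OCc2ccccc2)O1
F3 | step 13 | 6-{2-[2,4-bis(benzyloxy)-3-butanoyl-6-methoxy-5-methylphenyl]ethyl}-4-(benzyloxy)-2H-pyran-2-one | O=C1C=C(OCc2ccccc2)C=C(CCc2c(OC)c(C)c(OCc3ccccc3)c(C(=O)CCC)c2OCc2ccccc2)O1
F4 | step 13 | 5-(benzyloxy)-2-{[2,4-bis(benzyloxy)-3-butanoyl-6-methoxy-5-methylphenyl]methyl}benzene-1,3-diol | Oc1cc(OCc2ccccc2)cc(O)c1Cc1c(OC)c(C)c(OCc2ccccc2)c(C(=O)CCC)c1OCc1ccccc1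
F5 | step 11 | 1-[2,6-bis(benzyloxy)-3-(hydroxymethyl)-4-methoxy-5-methylphenyl]butan-1-one | OCc1c(OCc2ccccc2)c(C(=O)CCC)c(OCc2ccccc2)c(C)c1OC
F6 | step 11 | 1-[2,6-bis(benzyloxy)-3-(bromomethyl)-4-methoxy-5-methylphenyl]butan-1-one | BrCc1c(OCc2ccccc2)c(C(=O)CCC)c(OCc2ccccc2)c(C)c1OC
F7 | step 11 | 6-{2-[2,4-bis(benzyloxy)-3-butanoyl-6-methoxy-5-methylphenyl]ethyl}-3-{[2,6-bis(benzyloxy)-3-butanoyl-4-methoxy-5-methylphenyl]methyl}-4-hydroxy-2H-pyran-2-one | O=C1OC(CCc2c(OC)c(C)c(OCc3ccccc3)c(C(=O)CCC)c2OCc2ccccc2)=CC(O)=C1Cc1c(OCc2ccccc2)c(C)c(OC)c(C(=O)CCC)c1OCc1ccccc1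
F8 | step 3 | 1-[4,6-bis(benzyloxy)-2-hydroxy-3-methylphenyl]butan-1-one | CCCC(=O)c1c(O)c(C)c(OCc2ccccc2)cc1OCc1ccccc1
F9 | step 3 | 1-[4,6-bis(benzyloxy)-2-methoxy-3-methylphenyl]butan-1-one | CCCC(=O)c1c(OC)c(C)c(OCc2ccccc2)cc1OCc1ccccc1
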